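The lactone is removed first: C2 and C3 are the remains of an allyl group and O1 is a former ketone oxygen at C6a, so the target maps onto a trans-2-allyl-5-substituted tetrahydrofuran-3-one. That ring is made in one operation from a diazoketone: a copper carbenoid is trapped by the allyl ether oxygen (O4–C3a bond, ring closure) and the cyclic oxonium ylide hands the allyl group to carbon by a [2,3]-shift (C3a–C3 bond). The step exploits the substitution at C3a of the furo[3,2-b]furanone: bonded to ring oxygen O4 and to the C3 methylene, and trans to the C5 substituent on the tetrahydrofuran ring. The precursor is a 4-allyloxy-1-diazo-2-ketone carrying the pinocembrin 7-O-ether at the benzylic carbon.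

Key step: step 8

Assumption: the chelated 5-OH of the flavanone is carried unprotected throughout (its hydrogen bond to the C4 carbonyl should keep it out of the etherification, acylation, diazomethane and carbenoid steps), and methyl (E)-4-phenylbut-3-enoate and the L-series Shi ketone are taken as purchasable.

Step 1
Reactants: 1 methyl (E)-4-phenylbut-3-enoate
Product: 2 methyl 2-[(2S,3S)-3-phenyloxiran-2-yl]acetate
Conditions: ent-Shi ketone (1,2:4,5-di-O-isopropylidene-β-L-erythro-2,3-hexodiulo-2,6-pyranose, 0.3 eq), KHSO5 (as 2KHSO5·KHSO4·K2SO4), K2CO3, Bu4NHSO4 (cat.), MeCN–CH2(OMe)2, aq. Na2B4O7 buffer, 0 °C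
Reagents that add atoms: potassium peroxymonosulfate, [K+].[O-]S(=O)(=O)OO
Why: Shi asymmetric epoxidation: the chiral dioxirane generated from the ketone and KHSO5 transfers oxygen to the trans-disubstituted styrenyl alkene through a spiro transition state, and the L-series ketone should give the (2S,3S)-epoxide (both stereocenters set by the catalyst), the mirror image of the sense established for trans-β-alkylstyrenes with the D-fructose-derived ketone.

Step 2
Reactants: 2 methyl 2-[(2S,3S)-3-phenyloxiran-2-yl]acetate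
Product: 3 (4S,5R)-4-hydroxy-5-phenyldihydrofuran-2(3H)-one
Conditions: TsOH·H2O (10 mol%), H2O (2 eq), CH2Cl2, 0 °C → rt
Reagents that add atoms: water, O
Why: Acid-catalysed epoxy-ester lactonisation with neighbouring-group participation: the ester carbonyl oxygen opens the protonated epoxide at the benzylic carbon from the side opposite the leaving oxygen (inversion there, the other center untouched) and water hydrolyses the cyclic dialkoxycarbenium ion, so the trans-hydroxylactone should result with the two oxygens differentiated.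

Step 3
Reactants: 3 (4S,5R)-4-hydroxy-5-phenyldihydrofuran-2(3H)-one; 4 allyl 2,2,2-trichloroacetimidate
Product: 5 (4S,5R)-4-(allyloxy)-5-phenyldihydrofuran-2(3H)-one
Conditions: 4 (1.5 eq), TfOH (5 mol%), CH2Cl2–cyclohexane, 0 °C → rt
Reagents that add atoms: none
Why: Brønsted acid-catalysed O-alkylation of an alcohol with an O-allyl trichloroacetimidate, chosen because a β-hydroxylactone would eliminate to the butenolide under basic Williamson conditions; no stereocenter is involved.

Step 4
Reactants: 5 (4S,5R)-4-(allyloxy)-5-phenyldihydrofuran-2(3H)-one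
Product: 7 allyl (3S,4R)-3-(allyloxy)-4-hydroxy-4-phenylbutanoate, via potassium hydroxy-carboxylate 6 (not isolated)
Conditions: KOH (1.0 eq), THF–H2O, 0 °C; evaporate; allyl bromide (1.2 eq), DMF, 0 °C → rt; crude ester used without delay
Reagents that add atoms: potassium hydroxide, [K+].[OH-]; allyl bromide, C=CCBr
Why: Lactone saponification followed by SN2 O-alkylation of the carboxylate: one equivalent of hydroxide at 0 °C should add to the lactone carbonyl faster than it provokes β-elimination of the allyloxy group, and the allyl ester both prevents re-lactonisation of the freed benzylic alcohol and can be removed later without base.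

Step 5
Reactants: 7 allyl (3S,4R)-3-(allyloxy)-4-hydroxy-4-phenylbutanoate; 8 (S)-pinocembrin [(2S)-5,7-dihydroxy-2-phenylchroman-4-one]
Product: 9 allyl (3S,4S)-3-(allyloxy)-4-{[(2S)-5-hydroxy-4-oxo-2-phenylchroman-7-yl]oxy}-4-phenylbutanoate
Conditions: PPh3 (1.5 eq), DIAD (1.5 eq), THF, 0 °C → rt
Reagents that add atoms: none
Why: Mitsunobu etherification: the acidic, non-chelated 7-OH of pinocembrin is the pronucleophile and displaces the benzylic alkoxyphosphonium ion by SN2 with inversion, turning the (4R)-carbinol into the (4S)-aryl ether, while the 5-OH remains hydrogen-bonded to the C4 carbonyl and the unactivated phenyl ring together with the adjacent alkoxy group disfavours ionisation.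

Step 6
Reactants: 9 allyl (3S,4S)-3-(allyloxy)-4-{[(2S)-5-hydroxy-4-oxo-2-phenylchroman-7-yl]oxy}-4-phenylbutanoate
Product: 10 (3S,4S)-3-(allyloxy)-4-{[(2S)-5-hydroxy-4-oxo-2-phenylchroman-7-yl]oxy}-4-phenylbutanoic acid
Conditions: Pd(PPh3)4 (5 mol%), morpholine (5 eq), THF, rt; then aq. citric acid
Reagents that add atoms: none
Why: Tsuji–Trost deallylation: zerovalent palladium ionises only the allyl ester (carboxylate is a good leaving group, the alkoxide of the allyl alkyl ether is not) and morpholine traps the π-allyl fragment, so the acid is freed at room temperature without the hydroxide that would endanger the flavanone and the β-alkoxy acid.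

Step 7
Reactants: 10 (3S,4S)-3-(allyloxy)-4-{[(2S)-5-hydroxy-4-oxo-2-phenylchroman-7-yl]oxy}-4-phenylbutanoic acid
Product: 12 (2S)-7-{[(1S,2S)-2-(allyloxy)-5-diazo-4-oxo-1-phenylpentyl]oxy}-5-hydroxy-2-phenylchroman-4-one, via isobutyl mixed anhydride 11 (not isolated)
Conditions: i-BuOCOCl (1.05 eq), N-methylmorpholine (1.1 eq), THF, −20 °C; then CH2N2 (ca. 3 eq, Et2O solution made beforehand), −20 → 0 °C
Reagents that add atoms: diazomethane, C=[N+]=[N-]; isobutyl chloroformate, CC(C)COC(Cl)=O (its atoms stay only in intermediate 11)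
Why: Acylation of diazomethane by a mixed carbonic anhydride (the first stage of an Arndt–Eistert sequence) gives the terminal diazoketone under nearly neutral conditions; the chelated 5-OH is a poor partner for both the chloroformate and diazomethane.

Step 8
Reactants: 12 (2S)-7-{[(1S,2S)-2-(allyloxy)-5-diazo-4-oxo-1-phenylpentyl]oxy}-5-hydroxy-2-phenylchroman-4-one
Product: 14 (2S)-7-{(S)-[(2S,5R)-5-allyl-4-oxotetrahydrofuran-2-yl](phenyl)methoxy}-5-hydroxy-2-phenylchroman-4-one, via cyclic allyloxonium ylide 13 (not isolated)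
Conditions: Cu(acac)2 (10 mol%), THF, reflux, slow addition of 12 (final ca. 0.01 M)
Reagents that add atoms: none
Why: Cu(acac)2 decomposes the diazoketone with loss of N2 to an electrophilic copper carbenoid, the lone pair of the allyl ether oxygen adds to its carbon to give the five-membered cyclic oxonium ylide 13, and a suprafacial [2,3]-sigmatropic shift then moves the allyl group from oxygen to the ylide carbon with allylic transposition. The closest known reaction type is the copper-catalysed tandem oxonium ylide formation/[2,3]-rearrangement of 4-allyloxy-1-diazo-2-ketones to trans-2-allyl-5-alkyl tetrahydrofuran-3-ones. The tetrahydrofuran ring closes by O–C bond formation in a five-ring closure that is exo with respect to the breaking Cu=C bond (5-exo), the ketone carbon lying inside the new ring. The new stereocenter (the allyl-bearing carbon, R) is controlled by the existing ring carbon that carries the side chain: this substituent sits pseudo-equatorially in the envelope, the allyl group on oxygen lies anti to it, and the concerted shift delivers allyl to that same face of the ylide carbon, which gives the 2,5-trans ring. The step needs chemoselectivity for the allyl ether oxygen and for the [2,3]- over the [1,2]-shift: the dialkyl ether oxygen is the better donor and closes a five- and not a six-membered ring as the aryl ether oxygen would, the hydrogen-bonded 5-OH and the high dilution hold back O–H insertion, and Cu(acac)2 is the catalyst that favours ylide formation and the concerted shift.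

Step 9
Reactants: 14 (2S)-7-{(S)-[(2S,5R)-5-allyl-4-oxotetrahydrofuran-2-yl](phenyl)methoxy}-5-hydroxy-2-phenylchroman-4-one
Product: 15 (2S)-7-{(S)-[(2S,4R,5R)-5-allyl-4-hydroxytetrahydrofuran-2-yl](phenyl)methoxy}-5-hydroxy-2-phenylchroman-4-one
Conditions: LiBH(s-Bu)3 (2.2 eq), THF, −78 °C; then MeOH, aq. NH4Cl (no oxidative work-up)
Reagents that add atoms: none
Why: Diastereoselective ketone reduction with a bulky trialkylborohydride: hydride should approach the ring carbonyl from the face opposite the adjacent allyl group, which sets the carbinol center (4R, hydroxyl cis to allyl), while the flavanone carbonyl, present as a chelated lithium phenoxide once the first equivalent of hydride has been consumed by the 5-OH, should be too deactivated to react at −78 °C.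

Step 10
Reactants: 15 (2S)-7-{(S)-[(2S,4R,5R)-5-allyl-4-hydroxytetrahydrofuran-2-yl](phenyl)methoxy}-5-hydroxy-2-phenylchroman-4-one
Product: 18 (2S)-5-hydroxy-7-{(S)-[(3aR,5S,6aR)-2-hydroxyhexahydrofuro[3,2-b]furan-5-yl](phenyl)methoxy}-2-phenylchroman-4-one, via triol 16 (not isolated), via hydroxy-aldehyde 17 (not isolated)
Conditions: OsO4 (2 mol%), NaIO4 (4 eq), 2,6-lutidine (2 eq), dioxane–H2O (3:1), rt
Reagents that add atoms: osmium tetroxide, O=[Os](=O)(=O)=O (oxygen carrier); sodium periodate, [Na+].[O-]I(=O)(=O)=O (terminal oxidant)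
Why: Lemieux–Johnson oxidation: osmylation of the terminal alkene and periodate cleavage of the resulting glycol give the aldehyde, which the cis hydroxyl captures at once as the five-membered lactol; ozone is avoided because of the electron-rich phenolic ring.

Step 11
Reactants: 18 (2S)-5-hydroxy-7-{(S)-[(3aR,5S,6aR)-2-hydroxyhexahydrofuro[3,2-b]furan-5-yl](phenyl)methoxy}-2-phenylchroman-4-one
Product: 19 (3aR,5S,6aR)-5-{(S)-{[(2S)-5-hydroxy-4-oxo-2-phenylchroman-7-yl]oxy}(phenyl)methyl}tetrahydrofuro[3,2-b]furan-2(3H)-one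
Conditions: Ag2CO3 on Celite (excess), toluene, reflux, dark
Reagents that add atoms: none
Why: Fétizon oxidation: Ag2CO3 on Celite oxidises lactols to lactones on the neutral solid surface, which should leave the flavanone, its chelated phenol and the benzylic aryl ether intact; no stereocenter is affected.

Compound list
1 | methyl (E)-4-phenylbut-3-enoate | COC(=O)C/C=C/c1ccccc1 | starting material
2 | methyl 2-[(2S,3S)-3-phenyloxiran-2-yl]acetate | COC(=O)C[C@@H]1O[C@H]1c1ccccc1 | intermediate
3 | (4S,5R)-4-hydroxy-5-phenyldihydrofuran-2(3H)-one | O=C1C[C@H](O)[C@@H](c2ccccc2)O1 | intermediate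
4 | allyl 2,2,2-trichloroacetimidate | C=CCOC(=N)C(Cl)(Cl)Cl | starting material
5 | (4S,5R)-4-(allyloxy)-5-phenyldihydrofuran-2(3H)-one | O=C1C[C@H](OCC=C)[C@@H](c2ccccc2)O1 | intermediate
6 | potassium (3S,4R)-3-(allyloxy)-4-hydroxy-4-phenylbutanoate | [K+].[O-]C(=O)C[C@H](OCC=C)[C@H](O)c1ccccc1 | intermediate (not isolated)
7 | allyl (3S,4R)-3-(allyloxy)-4-hydroxy-4-phenylbutanoate | C=CCOC(=O)C[C@H](OCC=C)[C@H](O)c1ccccc1 | intermediate
8 | (S)-pinocembrin, (2S)-5,7-dihydroxy-2-phenylchroman-4-one | O=C1C[C@@H](c2ccccc2)Oc2cc(O)cc(O)c12 | starting material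
9 | allyl (3S,4S)-3-(allyloxy)-4-{[(2S)-5-hydroxy-4-oxo-2-phenylchroman-7-yl]oxy}-4-phenylbutanoate | C=CCOC(=O)C[C@H](OCC=C)[C@@H](Oc1cc(O)c2c(c1)O[C@H](c1ccccc1)CC2=O)c1ccccc1 | intermediate
10 | (3S,4S)-3-(allyloxy)-4-{[(2S)-5-hydroxy-4-oxo-2-phenylchroman-7-yl]oxy}-4-phenylbutanoic acid | OC(=O)C[C@H](OCC=C)[C@@H](Oc1cc(O)c2c(c1)O[C@H](c1ccccc1)CC2=O)c1ccccc1 | intermediate
11 | (3S,4S)-3-(allyloxy)-4-{[(2S)-5-hydroxy-4-oxo-2-phenylchroman-7-yl]oxy}-4-phenylbutanoic isobutyl carbonic anhydride | CC(C)COC(=O)OC(=O)C[C@H](OCC=C)[C@@H](Oc1cc(O)c2c(c1)O[C@H](c1ccccc1)CC2=O)c1ccccc1 | intermediate (not isolated)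
12 | (2S)-7-{[(1S,2S)-2-(allyloxy)-5-diazo-4-oxo-1-phenylpentyl]oxy}-5-hydroxy-2-phenylchroman-4-one | [N-]=[N+]=CC(=O)C[C@H](OCC=C)[C@@H](Oc1cc(O)c2c(c1)O[C@H](c1ccccc1)CC2=O)c1ccccc1 | intermediate (key-step precursor)
13 | (5S)-1-allyl-5-{(S)-{[(2S)-5-hydroxy-4-oxo-2-phenylchroman-7-yl]oxy}(phenyl)methyl}-3-oxooxolan-1-ium-2-ide | C=CC[O+]1[CH-]C(=O)C[C@H]1[C@@H](Oc1cc(O)c2c(c1)O[C@H](c1ccccc1)CC2=O)c1ccccc1 | intermediate (not isolated)
14 | (2S)-7-{(S)-[(2S,5R)-5-allyl-4-oxotetrahydrofuran-2-yl](phenyl)methoxy}-5-hydroxy-2-phenylchroman-4-one | C=CC[C@H]1O[C@H]([C@@H](Oc2cc(O)c3c(c2)O[C@H](c2ccccc2)CC3=O)c2ccccc2)CC1=O | intermediate (key-step product)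
15 | (2S)-7-{(S)-[(2S,4R,5R)-5-allyl-4-hydroxytetrahydrofuran-2-yl](phenyl)methoxy}-5-hydroxy-2-phenylchroman-4-one | C=CC[C@H]1O[C@H]([C@@H](Oc2cc(O)c3c(c2)O[C@H](c2ccccc2)CC3=O)c2ccccc2)C[C@H]1O | intermediate
16 | (2S)-7-{(S)-[(2S,4R,5R)-5-(2,3-dihydroxypropyl)-4-hydroxytetrahydrofuran-2-yl](phenyl)methoxy}-5-hydroxy-2-phenylchroman-4-one (both epimers at the new carbinol) | OCC(O)C[C@H]1O[C@H]([C@@H](Oc2cc(O)c3c(c2)O[C@H](c2ccccc2)CC3=O)c2ccccc2)C[C@H]1O | intermediate (not isolated)
17 | 2-[(2R,3R,5S)-3-hydroxy-5-{(S)-{[(2S)-5-hydroxy-4-oxo-2-phenylchroman-7-yl]oxy}(phenyl)methyl}tetrahydrofuran-2-yl]acetaldehyde | O=CC[C@H]1O[C@H]([C@@H](Oc2cc(O)c3c(c2)O[C@H](c2ccccc2)CC3=O)c2ccccc2)C[C@H]1O | intermediate (not isolated)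
18 | (2S)-5-hydroxy-7-{(S)-[(3aR,5S,6aR)-2-hydroxyhexahydrofuro[3,2-b]furan-5-yl](phenyl)methoxy}-2-phenylchroman-4-one (both anomers) | OC1C[C@H]2O[C@H]([C@@H](Oc3cc(O)c4c(c3)O[C@H](c3ccccc3)CC4=O)c3ccccc3)C[C@H]2O1 | intermediate
19 | (3aR,5S,6aR)-5-{(S)-{[(2S)-5-hydroxy-4-oxo-2-phenylchroman-7-yl]oxy}(phenyl)methyl}tetrahydrofuro[3,2-b]furan-2(3H)-one | O=C1C[C@H]2O[C@H]([C@@H](Oc3cc(O)c4c(c3)O[C@H](c3ccccc3)CC4=O)c3ccccc3)C[C@H]2O1 | target

Total step count: 11
Longest linear sequence: 11 steps (1 → 19); 4 and 8 are purchased and enter in steps 3 and 5.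

Steps most likely to fail

Step 8. Process at risk: the carbenoid is diverted before the five-membered ylide forms (O–H insertion at the phenol of a second molecule, or attack by the aryl ether oxygen followed by a [1,2]-benzylic shift), or the bulky flavanone erodes the trans selectivity. Fallback: keep the rearrangement but take the flavanone out of it and attach it afterwards. Setting out from 7, silylation (TBSOTf, 2,6-lutidine, CH2Cl2, −78 °C) should give allyl (3S,4R)-3-(allyloxy)-4-[(tert-butyldimethylsilyl)oxy]-4-phenylbutanoate F1. Deallylation as in step 6 should give (3S,4R)-3-(allyloxy)-4-[(tert-butyldimethylsilyl)oxy]-4-phenylbutanoic acid F2. Activation as in step 7 passes through (3S,4R)-3-(allyloxy)-4-[(tert-butyldimethylsilyl)oxy]-4-phenylbutanoic isobutyl carbonic anhydride F3 (not isolated) and, with diazomethane, should give (4S,5R)-4-(allyloxy)-5-[(tert-butyldimethylsilyl)oxy]-1-diazo-5-phenylpentan-2-one F4. Cu(acac)2 in THF at reflux should convert this, through (5S)-1-allyl-5-{(R)-[(tert-butyldimethylsilyl)oxy](phenyl)methyl}-3-oxooxolan-1-ium-2-ide F5 (not isolated), into (2R,5S)-2-allyl-5-{(R)-[(tert-butyldimethylsilyl)oxy](phenyl)methyl}dihydrofuran-3(2H)-one F6, a substrate of the ordinary silyloxyalkyl type. HF·pyridine in THF should free (2R,5S)-2-allyl-5-[(R)-hydroxy(phenyl)methyl]dihydrofuran-3(2H)-one F7. A Mitsunobu reaction of this alcohol with 8 (PPh3, DIAD, THF), which inverts the carbinol carbon, comes back to the route at 14.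

Step 5. Process at risk: substitution at the branched benzylic carbinol is slow, so that elimination, capture of the activated alcohol by the ester carbonyl (lactone formation) or partial ionisation with loss of configuration take over. Fallback: separate activation from substitution and use a pre-formed phenoxide. From 7, MsCl and Et3N (CH2Cl2, −20 °C) should give allyl (3S,4R)-3-(allyloxy)-4-[(methylsulfonyl)oxy]-4-phenylbutanoate F8. This mesylate is displaced with inversion by the 7-phenoxide of 8 (one equivalent of Cs2CO3, DMF, 0 °C → rt), which comes back to the route at 9.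

Step 9. Process at risk: poor facial selectivity, because the C5 side chain sits on the face that hydride must use, or competing reduction of the flavanone carbonyl. Fallback: accept the hydroxyl trans to the allyl group and correct the carbinol configuration in the ring closure. From 14, if reduction gives mainly the epimer (NaBH4, MeOH, −40 °C is the small-hydride alternative that may favour it), the product is (2S)-7-{(S)-[(2S,4S,5R)-5-allyl-4-hydroxytetrahydrofuran-2-yl](phenyl)methoxy}-5-hydroxy-2-phenylchroman-4-one F9. OsO4/NaIO4 as in step 10 should lead, through (2S)-7-{(S)-[(2S,4S,5R)-5-(2,3-dihydroxypropyl)-4-hydroxytetrahydrofuran-2-yl](phenyl)methoxy}-5-hydroxy-2-phenylchroman-4-one F10 (not isolated), to 2-[(2R,3S,5S)-3-hydroxy-5-{(S)-{[(2S)-5-hydroxy-4-oxo-2-phenylchroman-7-yl]oxy}(phenyl)methyl}tetrahydrofuran-2-yl]acetaldehyde F11, which stays open because a trans-fused lactol is strained. Pinnick oxidation (NaClO2, NaH2PO4, 2-methyl-2-butene, t-BuOH–H2O) should give 2-[(2R,3S,5S)-3-hydroxy-5-{(S)-{[(2S)-5-hydroxy-4-oxo-2-phenylchroman-7-yl]oxy}(phenyl)methyl}tetrahydrofuran-2-yl]acetic acid F12. Mitsunobu lactonisation (PPh3, DIAD, toluene, high dilution) then closes the lactone with inversion at the carbinol carbon and comes back to the route at the target 19.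

Further compounds
F1 | step 8 | allyl (3S,4R)-3-(allyloxy)-4-[(tert-butyldimethylsilyl)oxy]-4-phenylbutanoate | C=CCOC(=O)C[C@H](OCC=C)[C@H](O[Si](C)(C)C(C)(C)C)c1ccccc1
F2 | step 8 | (3S,4R)-3-(allyloxy)-4-[(tert-butyldimethylsilyl)oxy]-4-phenylbutanoic acid | OC(=O)C[C@H](OCC=C)[C@H](O[Si](C)(C)C(C)(C)C)c1ccccc1
F3 | step 8 | (3S,4R)-3-(allyloxy)-4-[(tert-butyldimethylsilyl)oxy]-4-phenylbutanoic isobutyl carbonic anhydride | CC(C)COC(=O)OC(=O)C[C@H](OCC=C)[C@H](O[Si](C)(C)C(C)(C)C)c1ccccc1
F4 | step 8 | (4S,5R)-4-(allyloxy)-5-[(tert-butyldimethylsilyl)oxy]-1-diazo-5-phenylpentan-2-one | [N-]=[N+]=CC(=O)C[C@H](OCC=C)[C@H](O[Si](C)(C)C(C)(C)C)c1ccccc1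
F5 | step 8 | (5S)-1-allyl-5-{(R)-[(tert-butyldimethylsilyl)oxy](phenyl)methyl}-3-oxooxolan-1-ium-2-ide | C=CC[O+]1[CH-]C(=O)C[C@H]1[C@H](O[Si](C)(C)C(C)(C)C)c1ccccc1
F6 | step 8 | (2R,5S)-2-allyl-5-{(R)-[(tert-butyldimethylsilyl)oxy](phenyl)methyl}dihydrofuran-3(2H)-one | C=CC[C@H]1O[C@H]([C@H](O[Si](C)(C)C(C)(C)C)c2ccccc2)CC1=O
F7 | step 8 | (2R,5S)-2-allyl-5-[(R)-hydroxy(phenyl)methyl]dihydrofuran-3(2H)-one | C=CC[C@H]1O[C@H]([C@H](O)c2ccccc2)CC1=O
F8 | step 5 | allyl (3S,4R)-3-(allyloxy)-4-[(methylsulfonyl)oxy]-4-phenylbutanoate | C=CCOC(=O)C[C@H](OCC=C)[C@H](OS(C)(=O)=O)c1ccccc1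
F9 | step 9 | (2S)-7-{(S)-[(2S,4S,5R)-5-allyl-4-hydroxytetrahydrofuran-2-yl](phenyl)methoxy}-5-hydroxy-2-phenylchroman-4-one | C=CC[C@H]1O[C@H]([C@@H](Oc2cc(O)c3c(c2)O[C@H](c2ccccc2)CC3=O)c2ccccc2)C[C@@H]1O
F10 | step 9 | (2S)-7-{(S)-[(2S,4S,5R)-5-(2,3-dihydroxypropyl)-4-hydroxytetrahydrofuran-2-yl](phenyl)methoxy}-5-hydroxy-2-phenylchroman-4-one | OCC(O)C[C@H]1O[C@H]([C@@H](Oc2cc(O)c3c(c2)O[C@H](c2ccccc2)CC3=O)c2ccccc2)C[C@@H]1O
F11 | step 9 | 2-[(2R,3S,5S)-3-hydroxy-5-{(S)-{[(2S)-5-hydroxy-4-oxo-2-phenylchroman-7-yl]oxy}(phenyl)methyl}tetrahydrofuran-2-yl]acetaldehyde | O=CC[C@H]1O[C@H]([C@@H](Oc2cc(O)c3c(c2)O[C@H](c2ccccc2)CC3=O)c2ccccc2)C[C@@H]1O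
F12 | step 9 | 2-[(2R,3S,5S)-3-hydroxy-5-{(S)-{[(2S)-5-hydroxy-4-oxo-2-phenylchroman-7-yl]oxy}(phenyl)methyl}tetrahydrofuran-2-yl]acetic acid | OC(=O)C[C@H]1O[C@H]([C@@H](Oc2cc(O)c3c(c2)O[C@H](c2ccccc2)CC3=O)c2ccccc2)C[C@@H]1O
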